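I started from a small charge: ash held 10.0 mM of partner against 20 mM of substrate, and I had to say what that was worth at the end.

| setting | north | cedar | ash |
|---|---|---|---|
| substrate | 13 mM | 20 mM | 20 mM |
| partner | 21 mM (in portions, 4) | 21.0 mM (in portions, 4) | 10.0 mM |
| remark | run made earlier; portions every 1.0 min | the portions of partner follow each other after 1.0 min, the first at the start | everything together at the start |
| time |  | 10 min | 10 min |

- north (time / min: bis adduct / %): 0.833: 0; 2.00: 1.1; 4.00: 5.0; 6.00: 11.5

(standard deviation of a reading: 0.5 percentage points)

1. which one finishes higher in amount of bis adduct, in percent of the substrate charged ("neither" within 2 percentage points) (cedar / ash / neither)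
2. amount of bis adduct at the end, in percent of the substrate charged, cedar
3. amount of bis adduct at the end, in percent of the substrate charged, ash

- a reading or a percentage of bis adduct counts all its forms, free or not

I wrote the balance of partner, the limiting reagent in ash. I took a bis adduct to hold two partners, as its name says, so I divided the partner charge by two and then by the substrate charge. For ash this gave 25.0%. I called this number the bis ceiling: the amount of bis adduct that the partner charge can make, in percent of the substrate charged. For cedar, with its portions counted whole, it was 52.5%, which is 2.10 times the value for ash. So I expected cedar to finish higher.

Was one number enough? I tested it on north, whose ceiling was 80.8%. North read 11.5% at 6.00 min, which is 14.2% of that ceiling. That reading stood under the ceiling and had risen from 5.0% at 4.00 min, so the ceiling bounded north at that time without giving its amount. I committed to the order, cedar over ash, and to each end value under its own ceiling.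

The forecast also said cedar, with 8% for cedar and 1% for ash. Its grounds were “a fast first addition and a much slower second one”.

The flasks gave cedar, with 16.4% in cedar and 4.86% in ash. Cedar stood 8.4 percentage points above the forecast and at 31.2% of its ceiling. Ash stood at 19.4% of its ceiling.

    partner + first product → bis adduct (k = 6.00 L mol⁻¹ min⁻¹)
    substrate + partner → first product (k = 11.0 L mol⁻¹ min⁻¹)
    substrate + bis adduct ⇌ idle adduct, settled at all times (K = 390 L mol⁻¹)
    bis adduct → over-reaction product (k = 3.90 × 10⁻⁵ min⁻¹)

In ash at 10.0 min, first product was being made 3.30 times faster than it was used, each step taken net. The flask then held 32.5% first product against 4.86% bis adduct, all forms counted. A neighbour of ash with 5.0 mM of substrate and the same partner charge had a ceiling of 100% by the same reckoning. Computed, it ended at 13.4% bis adduct, with 43.4% first product.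

The runs are calculated with made-up constants; scatter was added.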